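**Retrosynthetic overview**
1. Target 16 ⇐ spiro ketone 15: the C7 exocyclic methylene comes from the C7 ketone by titanium-methylidene olefination.
2. 15 ⇐ bromohydrin 12: ring A is closed last, on the preformed ring B, by forming the C6–C11 bond (spiro centre) from an enantiopure bromiranium ion and the ketone enol.
3. All halogen-bearing stereocentres are traced back to C–O bonds: C10–O from asymmetric epoxidation of a prenyl group (then SN2 bromide), and the C2/C3 epoxide of (S)-limonene (Cl by SN2 at C2, then C3–OH to C3–Br with retention).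
4. Skeleton: (S)-limonene (ring B, C6, C7, C8) plus prenyl bromide (C9–C11 and the gem-dimethyl), joined by alkylation of a methyl ketone.

Assumption: (S)-(−)-limonene, prenyl bromide and the L-fructose-derived Shi ketone are bought; atom labels C1–C11 are those of the target (ring B = C1–C5, spiro C6, ring A = C7–C11) and are used for the corresponding atoms of every intermediate.

**Step 1**
Reactants: 1 (4S)-1-methyl-4-(prop-1-en-2-yl)cyclohex-1-ene ((S)-limonene)
Product: 3 (1R,4S,6S)-1-methyl-4-(prop-1-en-2-yl)-7-oxabicyclo[4.1.0]heptane (trans-limonene oxide of the S series), via bromohydrin 2 (not isolated)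
Conditions: NBS (1.05 equiv), acetone/H2O 4:1, 0 °C; then 6 M aq. NaOH, 0 °C → rt
Reagents that add atoms: water, O
Why: Electrophilic bromohydroxylation takes place at the more electron-rich trisubstituted ring alkene by diaxial (Fürst–Plattner) Markovnikov opening of the bromonium ion, which puts the new C3–O bond on the tertiary carbon cis to the equatorial isopropenyl group, and intramolecular Williamson closure of 2 with inversion at C2 then gives the trans-epoxide as essentially one diastereomer.

**Step 2**
Reactants: 3 (1R,4S,6S)-1-methyl-4-(prop-1-en-2-yl)-7-oxabicyclo[4.1.0]heptane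
Product: 5 1-[(1S,3S,6R)-6-methyl-7-oxabicyclo[4.1.0]heptan-3-yl]ethan-1-one, via ozonide 4 (not isolated)
Conditions: O3, CH2Cl2, −78 °C; then Me2S, −78 °C → rt
Reagents that add atoms: ozone, [O-][O+]=O
Why: Ozonolysis with reductive work-up cleaves the only C=C bond, the isopropenyl group, to the methyl ketone, while the epoxide is inert and no stereocentre is touched.

**Step 3**
Reactants: 5 1-[(1S,3S,6R)-6-methyl-7-oxabicyclo[4.1.0]heptan-3-yl]ethan-1-one
Product: 6 1-[(1S,3R,4R)-3-chloro-4-hydroxy-4-methylcyclohexyl]ethan-1-one
Conditions: LiCl (5 equiv), AcOH (3 equiv), THF, rt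
Reagents that add atoms: lithium chloride, [Li+].[Cl-]
Why: Mildly acidic nucleophilic epoxide opening is an SN2 attack of chloride at the less substituted carbon C2 in the trans-diaxial (Fürst–Plattner) mode open to this epoxide diastereomer, so C2 is inverted to carry an axial chlorine and the tertiary C3–O bond stays as an axial hydroxyl.

**Step 4**
Reactants: 6 1-[(1S,3R,4R)-3-chloro-4-hydroxy-4-methylcyclohexyl]ethan-1-one
Product: 7 1-[(1S,3R,4R)-4-bromo-3-chloro-4-methylcyclohexyl]ethan-1-one
Conditions: HBr (33% in AcOH), CH2Cl2, 0 °C → rt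
Reagents that add atoms: hydrogen bromide, Br
Why: SN1 substitution of the tertiary alcohol with neighbouring-group participation of the anti-periplanar axial chlorine returns bromide to C3 on the face the hydroxyl left (net retention, bromine axial, methyl equatorial), which is also the thermodynamically preferred tertiary bromide under these reversible conditions, so the trans C2–Cl/C3–Br pair of the target is fixed.

**Step 5**
Reactants: 7 1-[(1S,3R,4R)-4-bromo-3-chloro-4-methylcyclohexyl]ethan-1-one; 8 1-bromo-3-methylbut-2-ene (prenyl bromide)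
Product: 10 1-[(1S,3R,4R)-4-bromo-3-chloro-4-methylcyclohexyl]-5-methylhex-4-en-1-one, via lithium enolate 9 (not isolated)
Conditions: LiN(i-Pr)2 (1.0 equiv), THF, −78 °C; then 8 (1.5 equiv), DMPU, −78 → −40 °C
Reagents that add atoms: none
Why: Kinetic deprotonation on the methyl side of the methyl ketone followed by SN2 alkylation of the lithium enolate with the allylic bromide attaches C9–C11, and the low temperature, the exact base stoichiometry and the fast electrophile keep the tertiary bromide and the secondary chloride from E2 loss or intramolecular displacement.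

**Step 6**
Reactants: 10 1-[(1S,3R,4R)-4-bromo-3-chloro-4-methylcyclohexyl]-5-methylhex-4-en-1-one
Product: 11 1-[(1S,3R,4R)-4-bromo-3-chloro-4-methylcyclohexyl]-3-[(2S)-3,3-dimethyloxiran-2-yl]propan-1-one
Conditions: L-fructose-derived Shi ketone (30 mol %), KHSO5, K2CO3, Bu4NHSO4, aq. Na2B4O7 buffer (pH 10.5), MeCN/CH2(OMe)2, 0 °C
Reagents that add atoms: potassium peroxymonosulfate KHSO5, [K+].[O-]S(=O)(=O)OO
Why: Shi asymmetric epoxidation (chiral dioxirane formed catalytically from the ketone) of the only alkene, a trisubstituted prenyl terminus, is catalyst-controlled, and the L-fructose-derived ketone delivers oxygen to the face that gives the (S)-configured C10–O bond, the D-fructose-derived ketone giving the (R)-epoxide with this olefin class.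

**Step 7**
Reactants: 11 1-[(1S,3R,4R)-4-bromo-3-chloro-4-methylcyclohexyl]-3-[(2S)-3,3-dimethyloxiran-2-yl]propan-1-one
Product: 12 (4R)-4-bromo-1-[(1S,3R,4R)-4-bromo-3-chloro-4-methylcyclohexyl]-5-hydroxy-5-methylhexan-1-one
Conditions: LiBr (5 equiv), AcOH (2 equiv), THF, 0 °C → rt
Reagents that add atoms: lithium bromide, [Li+].[Br-]
Why: Regioselective SN2 opening of the trisubstituted epoxide by the strongly nucleophilic bromide under weakly acidic conditions occurs at the secondary carbon C10 with inversion, which turns the C10–O stereocentre into the (10R) C–Br stereocentre of the target and leaves a tertiary carbinol at C11 as a latent leaving group.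

**Step 8**
Reactants: 12 (4R)-4-bromo-1-[(1S,3R,4R)-4-bromo-3-chloro-4-methylcyclohexyl]-5-hydroxy-5-methylhexan-1-one
Product: 15 (2R,3R,6R,10R)-3,10-dibromo-2-chloro-3,11,11-trimethylspiro[5.5]undecan-7-one, via bromiranium ion 13 (not isolated), via enol 14 (not isolated)
Conditions: CF3SO3H (20 mol %), (CF3)2CHOH/CH2Cl2 1:1, −20 → 0 °C
Reagents that add atoms: none
Why: Proposed new method: an acid-triggered, enantiospecific bromiranium spirocyclization terminated by a simple ketone enol, in which the strong acid in the ionizing, weakly nucleophilic fluorinated alcohol ionizes the tertiary C11 carbinol with anti participation of the C10 bromine to give the configurationally stable ion 13 (no alkene is present to scramble it by bromonium transfer), capture by the carbonyl oxygen is reversible and unproductive, and the acid-equilibrated tetrasubstituted enol 14 (its two geometries interconvert through the ketone, a Curtin–Hammett situation) alkylates C11 irreversibly through a chair transition state with C10–Br equatorial and with attack from the equatorial direction of ring B, anti to the axial C2 chlorine of the chair that keeps the C3 methyl equatorial, which sets the spiro centre C6 with C7 cis to the C2 chlorine and C1 cis to the C10 bromine while C10 keeps its configuration; the closest known reaction types are enantiospecific bromiranium-initiated cation–olefin cyclizations started from enantiopure bromohydrins or vicinal bromochlorides in fluorinated alcohols and the Lewis-acid α-tert-alkylation of enol derivatives, neither of which has been shown with an unactivated ketone enol as terminator forming a spiro quaternary carbon.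

**Step 9**
Reactants: 15 (2R,3R,6R,10R)-3,10-dibromo-2-chloro-3,11,11-trimethylspiro[5.5]undecan-7-one
Product: 16 (2R,3R,6S,10R)-3,10-dibromo-2-chloro-3,11,11-trimethyl-7-methylidenespiro[5.5]undecane (target)
Conditions: Cp2Ti(μ-CH2)(μ-Cl)AlMe2 (2 equiv), pyridine, THF/toluene, −40 → 0 °C
Reagents that add atoms: Cp2Ti(μ-CH2)(μ-Cl)AlMe2, [Ti+4].[CH2-2].[Cl-].[Al+3].[CH3-].[CH3-].c1cc[cH-]c1.c1cc[cH-]c1
Why: Tebbe methylenation (titanium methylidene, [2+2] addition to the carbonyl and cycloreversion) is non-basic and non-reducing, so the hindered C7 ketone next to the spiro centre becomes the exocyclic methylene without E2 loss of the tertiary bromide or reductive loss of the vicinal dihalide, and the C6 descriptor changes from R to S only because the CIP rank of C7 drops below that of C11.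

**Compound list**
1 | (4S)-1-methyl-4-(prop-1-en-2-yl)cyclohex-1-ene, (S)-(−)-limonene | CC1=CC[C@H](CC1)C(C)=C | starting material
2 | (1R,2R,4S)-2-bromo-1-methyl-4-(prop-1-en-2-yl)cyclohexan-1-ol | C[C@@]1(O)CC[C@H](C(C)=C)C[C@H]1Br | intermediate (not isolated)
3 | (1R,4S,6S)-1-methyl-4-(prop-1-en-2-yl)-7-oxabicyclo[4.1.0]heptane | C[C@@]12CC[C@H](C(C)=C)C[C@@H]1O2 | intermediate
4 | 3-methyl-3-[(1S,3S,6R)-6-methyl-7-oxabicyclo[4.1.0]heptan-3-yl]-1,2,4-trioxolane (both epimers at the trioxolane carbon) | C[C@@]12CC[C@H](C3(C)OCOO3)C[C@@H]1O2 | intermediate (not isolated)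
5 | 1-[(1S,3S,6R)-6-methyl-7-oxabicyclo[4.1.0]heptan-3-yl]ethan-1-one | C[C@@]12CC[C@H](C(C)=O)C[C@@H]1O2 | intermediate
6 | 1-[(1S,3R,4R)-3-chloro-4-hydroxy-4-methylcyclohexyl]ethan-1-one | C[C@@]1(O)CC[C@H](C(C)=O)C[C@H]1Cl | intermediate
7 | 1-[(1S,3R,4R)-4-bromo-3-chloro-4-methylcyclohexyl]ethan-1-one | C[C@@]1(Br)CC[C@H](C(C)=O)C[C@H]1Cl | intermediate
8 | 1-bromo-3-methylbut-2-ene (prenyl bromide) | CC(C)=CCBr | starting material
9 | lithium 1-[(1S,3R,4R)-4-bromo-3-chloro-4-methylcyclohexyl]ethen-1-olate | C[C@@]1(Br)CC[C@H](C(=C)O[Li])C[C@H]1Cl | intermediate (not isolated)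
10 | 1-[(1S,3R,4R)-4-bromo-3-chloro-4-methylcyclohexyl]-5-methylhex-4-en-1-one | C[C@@]1(Br)CC[C@H](C(=O)CCC=C(C)C)C[C@H]1Cl | intermediate
11 | 1-[(1S,3R,4R)-4-bromo-3-chloro-4-methylcyclohexyl]-3-[(2S)-3,3-dimethyloxiran-2-yl]propan-1-one | C[C@@]1(Br)CC[C@H](C(=O)CC[C@@H]2OC2(C)C)C[C@H]1Cl | intermediate
12 | (4R)-4-bromo-1-[(1S,3R,4R)-4-bromo-3-chloro-4-methylcyclohexyl]-5-hydroxy-5-methylhexan-1-one | C[C@@]1(Br)CC[C@H](C(=O)CC[C@@H](Br)C(C)(C)O)C[C@H]1Cl | intermediate
13 | (2R)-2-{3-[(1S,3R,4R)-4-bromo-3-chloro-4-methylcyclohexyl]-3-oxopropyl}-3,3-dimethylbromiran-1-ium | C[C@@]1(Br)CC[C@H](C(=O)CC[C@H]2[Br+]C2(C)C)C[C@H]1Cl | intermediate (not isolated)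
14 | (2R)-2-{3-[(3R,4R)-4-bromo-3-chloro-4-methylcyclohexylidene]-3-hydroxypropyl}-3,3-dimethylbromiran-1-ium (enol, both geometries) | C[C@@]1(Br)CCC(=C(O)CC[C@H]2[Br+]C2(C)C)C[C@H]1Cl | intermediate (not isolated)
15 | (2R,3R,6R,10R)-3,10-dibromo-2-chloro-3,11,11-trimethylspiro[5.5]undecan-7-one | O=C1CC[C@@H](Br)C(C)(C)[C@]12CC[C@@](C)(Br)[C@H](Cl)C2 | intermediate
16 | (2R,3R,6S,10R)-3,10-dibromo-2-chloro-3,11,11-trimethyl-7-methylidenespiro[5.5]undecane | C=C1CC[C@@H](Br)C(C)(C)[C@]12CC[C@@](C)(Br)[C@H](Cl)C2 | target

**Totals and risks**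
Total step count: 9. Longest linear sequence: 9 steps (from 1).

The three steps most likely to fail:

Step 8 (the proposed new step). The risks are that the ion is held as the oxygen-cyclized enol ether, that the ring B tertiary bromide ionizes, or that facial selectivity at C6 is low. The fallback uses established reactions and sets out from 12. Silylation with Me3SiOTf and Et3N in CH2Cl2 at 0 °C gives (4R)-4-bromo-1-[(3R,4R)-4-bromo-3-chloro-4-methylcyclohexylidene]-5-methyl-1,5-bis(trimethylsilyloxy)hexane F2, the tetrasubstituted silyl enol ether that also carries the C11 silyl ether. Treatment of this with TiCl4 in CH2Cl2 at −78 °C ionizes the tertiary silyl ether with bromine participation and joins C11 to C6 in a Lewis-acid tert-alkylation of a silyl enol ether. The route is rejoined at 15. Only the enol-ether geometry that fits the chair transition state gives 15, so the yield ceiling is lower and the C6 epimer has to be separated.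

Step 7. Bromide may enter at the tertiary C11 instead, or the γ,δ-epoxy ketone may close to a bicyclic ketal under acid. The fallback bypasses steps 6 and 7 and sets out from 10. Plain electrophilic bromohydroxylation (NBS, THF/H2O, 0 °C) proceeds by Markovnikov opening of the bromonium ion and gives 12 together with its C10 epimer, (4S)-4-bromo-1-[(1S,3R,4R)-4-bromo-3-chloro-4-methylcyclohexyl]-5-hydroxy-5-methylhexan-1-one F1. The two are diastereomers and are separated by chromatography. The route is rejoined at 12 at the cost of half the material.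

Step 9. The ketone is flanked by the spiro quaternary carbon and may react slowly or lose the tertiary bromide. The fallback sets out from 15 and replaces the titanium carbene by an addition–elimination (Peterson) sequence. Me3SiCH2MgCl with anhydrous CeCl3 in THF at −78 → 0 °C adds to the ketone to give (2R,3R,6R,10R)-3,10-dibromo-2-chloro-3,11,11-trimethyl-7-[(trimethylsilyl)methyl]spiro[5.5]undecan-7-ol F3 (either configuration at C7). BF3·OEt2 in CH2Cl2 at −20 °C then effects the acid-mediated elimination of the β-hydroxysilane, and the route is rejoined at 16.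

**Further compounds**
F1 | step 7 | (4S)-4-bromo-1-[(1S,3R,4R)-4-bromo-3-chloro-4-methylcyclohexyl]-5-hydroxy-5-methylhexan-1-one | C[C@@]1(Br)CC[C@H](C(=O)CC[C@H](Br)C(C)(C)O)C[C@H]1Cl
F2 | step 8 | (4R)-4-bromo-1-[(3R,4R)-4-bromo-3-chloro-4-methylcyclohexylidene]-5-methyl-1,5-bis(trimethylsilyloxy)hexane (both enol ether geometries) | C[C@@]1(Br)CCC(=C(O[Si](C)(C)C)CC[C@@H](Br)C(C)(C)O[Si](C)(C)C)C[C@H]1Cl
F3 | step 9 | (2R,3R,6R,10R)-3,10-dibromo-2-chloro-3,11,11-trimethyl-7-[(trimethylsilyl)methyl]spiro[5.5]undecan-7-ol (either configuration at C7) | C[Si](C)(C)CC1(O)CC[C@@H](Br)C(C)(C)[C@]12CC[C@@](C)(Br)[C@H](Cl)C2
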